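**Retrosynthetic overview**
- The enal comes last, by allylic oxidation of the isopropenyl methyl; the α-methylene lactone comes from a fused isoxazoline by ester reduction, N–O cleavage, ketone methylenation and oxidative lactonisation.
- Key step: a magnesium-alkoxide-directed nitrile oxide [3+2] cycloaddition on a cyclohexenol builds the fused five-membered heterocycle that becomes the lactone and sets C7 and C8.
- The cyclohexenol comes from a cyclohexa-1,3-diene by singlet-oxygen [4+2] cycloaddition (oxygen at C6 and C9) and Mitsunobu inversion at C6.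
- The diene comes from (1R,5R)-verbenone by vinyl conjugate addition and cyclobutane fragmentation, which supply C10 (Me, vinyl) and C5 (isopropenyl).
- Ring order: cyclohexane bought with the terpene → transient 1,2-dioxine → isoxazoline → γ-lactone.

Assumption: (1R,5R)-(+)-verbenone is bought as such (it is the oxidation product of cheap (+)-α-pinene).
Naming: ring carbons carry elemane numbers (C10 quaternary with Me and vinyl, then C9, C8, C7, C6, C5); β is the face of the C10 methyl, α the face of the C10 vinyl.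

**Step 1**
Reactants: 1 (1R,5R)-(+)-verbenone; 2 vinylmagnesium bromide
Product: 3 (1R,4S,5S)-4-ethenyl-4,6,6-trimethylbicyclo[3.1.1]heptan-2-one
Conditions: 2 (1.5 equiv), CuI (10 mol %), THF, −30 → 0 °C; aq. NH4Cl
Reagents that add atoms: vinylmagnesium bromide (C=C[Mg]Br)
Why: Copper-catalysed 1,4-addition (conjugate addition) of the vinyl Grignard reagent takes place on the enone face opposite the gem-dimethyl bridge, so the new quaternary centre carries vinyl anti and methyl syn to that bridge.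

**Step 2**
Reactants: 3 (1R,4S,5S)-4-ethenyl-4,6,6-trimethylbicyclo[3.1.1]heptan-2-one
Product: 4 (4S,5S)-5-ethenyl-5-methyl-4-(prop-1-en-2-yl)cyclohex-1-en-1-yl acetate
Conditions: Ac2O, Zn(OAc)2, BF3·OEt2, 0 °C → rt
Reagents that add atoms: acetic anhydride (CC(=O)OC(C)=O)
Why: Lewis-acid-promoted fragmentation of the cyclobutyl ketone (Grob-type ring opening) cleaves the strained C1–C6 bond, the tertiary cation loses a proton to give the isopropenyl group and the enol is trapped as its acetate, leaving both stereocentres untouched with vinyl and isopropenyl trans.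

**Step 3**
Reactants: 4 (4S,5S)-5-ethenyl-5-methyl-4-(prop-1-en-2-yl)cyclohex-1-en-1-yl acetate
Product: 5 (4S,5S)-5-ethenyl-5-methyl-4-(prop-1-en-2-yl)cyclohex-2-en-1-one
Conditions: Pd(OAc)2 (5 mol %), dppe (5 mol %), Bu3SnOMe (20 mol %), allyl methyl carbonate, MeCN, 80 °C
Reagents that add atoms: none
Why: Tsuji–Saegusa-type palladium-catalysed dehydrogenation: the tin enolate released from the enol acetate is transmetallated to palladium, β-hydride elimination can only occur toward C6, and allyl methyl carbonate takes up the hydride as propene.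

**Step 4**
Reactants: 5 (4S,5S)-5-ethenyl-5-methyl-4-(prop-1-en-2-yl)cyclohex-2-en-1-one
Product: 7 (3S,4S)-3-ethenyl-3-methyl-4-(prop-1-en-2-yl)cyclohexa-1,5-dien-1-yl trifluoromethanesulfonate, via lithium dienolate 6 (not isolated)
Conditions: LDA, THF, −78 °C; then PhNTf2, −78 → 0 °C
Reagents that add atoms: N-phenylbis(trifluoromethanesulfonimide) (O=S(=O)(N(c1ccccc1)S(=O)(=O)C(F)(F)F)C(F)(F)F)
Why: Kinetic deprotonation at the only α′ CH2 (C9) gives the cross-conjugated lithium dienolate, which is O-triflated by PhNTf2 (enol triflate formation) without touching the γ stereocentre.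

**Step 5**
Reactants: 7 (3S,4S)-3-ethenyl-3-methyl-4-(prop-1-en-2-yl)cyclohexa-1,5-dien-1-yl trifluoromethanesulfonate
Product: 8 (5R,6S)-5-ethenyl-5-methyl-6-(prop-1-en-2-yl)cyclohexa-1,3-diene
Conditions: Pd(PPh3)4 (5 mol %), Bu3SnH, LiCl, THF, rt
Reagents that add atoms: none
Why: Palladium-catalysed reduction of the vinyl triflate (oxidative addition, hydride transfer from tin, reductive elimination) gives the cyclohexa-1,3-diene at room temperature, where [1,5]-hydrogen shifts are still slow.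

**Step 6**
Reactants: 8 (5R,6S)-5-ethenyl-5-methyl-6-(prop-1-en-2-yl)cyclohexa-1,3-diene
Product: 10 5β-isopropenyl-10β-methyl-10α-vinylcyclohex-7-ene-6α,9α-diol, via epidioxide 9 (not isolated)
Conditions: O2, hν, tetraphenylporphyrin (cat.), CH2Cl2, −40 °C; then thiourea, MeOH, rt
Reagents that add atoms: oxygen (O=O)
Why: [4+2] Cycloaddition of singlet oxygen to the ring diene (far faster than any ene reaction at the isopropenyl group) occurs on the α face, opposite the C10 methyl and C5 isopropenyl groups, so O6 and O9 are both α, and thiourea then reduces the O–O bond to the cis-diol.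

**Step 7**
Reactants: 10 5β-isopropenyl-10β-methyl-10α-vinylcyclohex-7-ene-6α,9α-diol
Product: 11 6β-acetoxy-5β-isopropenyl-10β-methyl-10α-vinylcyclohex-7-en-9α-ol
Conditions: PPh3, DIAD, AcOH, toluene, −20 °C → rt
Reagents that add atoms: acetic acid (CC(=O)O)
Why: Mitsunobu reaction: the unhindered allylic 6-OH is activated and displaced by acetate with SN2 inversion (6α-OH → 6β-OAc), whereas the neopentyl 9-OH next to the quaternary carbon cannot be displaced.

**Step 8**
Reactants: 11 6β-acetoxy-5β-isopropenyl-10β-methyl-10α-vinylcyclohex-7-en-9α-ol; 12 ethyl 2-chloro-2-(hydroxyimino)acetate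
Product: 15 ethyl 6β-acetoxy-9α-hydroxy-2-isoxazoline-3-carboxylate cis-fused on the α face (isoxazoline O on C8; isoxazoline C3 on C7), via bromomagnesium alkoxide 13 (not isolated), via nitrile oxide 14 (not isolated)
Conditions: i-PrOH, EtMgBr, CH2Cl2, 0 °C; then 12 (slow addition), 0 °C → rt
Reagents that add atoms: ethyl 2-chloro-2-(hydroxyimino)acetate (CCOC(=O)C(Cl)=NO)
Why: 1,3-Dipolar ([3+2]) cycloaddition of the nitrile oxide is accelerated and steered by the magnesium alkoxide at C9, which binds the dipole and delivers its oxygen to the neighbouring C8 and its carbon to C7 on the α face (syn to O9, anti to the C10 methyl and the 6β-acetate), creating C7 and C8 cis in one step and outrunning the unactivated vinyl and isopropenyl groups.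

**Step 9**
Reactants: 15 isoxazoline ester; 16 angelic acid
Product: 18 ethyl 6β-acetoxy-9α-angeloyloxy-2-isoxazoline-3-carboxylate (same α-fused isoxazoline), via mixed anhydride 17 (not isolated)
Conditions: 16, 2,4,6-trichlorobenzoyl chloride, Et3N, toluene, rt; then 15, DMAP, 70 °C
Reagents that add atoms: angelic acid (C/C=C(/C)C(=O)O)
Why: Yamaguchi esterification via the mixed anhydride acylates the single free hydroxyl (C9) and is the usual way to install an angelate with little Z-to-E isomerisation; no stereocentre is affected.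

**Step 10**
Reactants: 18 isoxazoline ester angelate
Product: 19 6β-acetoxy-9α-angeloyloxy-3-(hydroxymethyl)-2-isoxazoline (same α-fused isoxazoline)
Conditions: NaBH4, EtOH, 0 °C
Reagents that add atoms: none
Why: Hydride reduction: the ester on the C=N carbon is activated like an α-imino ester and is reduced by NaBH4 at 0 °C, while the acetate, the angelate and the isoxazoline C=N bond survive.

**Step 11**
Reactants: 19 3-(hydroxymethyl)isoxazoline
Product: 21 6β-acetoxy-9α-angeloyloxy-8α,12-dihydroxy-13-norelema-1,3-dien-11-one (5αH,7βH,8βH), via hydroxy imine 20 (not isolated)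
Conditions: Mo(CO)6, MeCN–H2O, 80 °C
Reagents that add atoms: water (O)
Why: Mo(CO)6-mediated reductive N–O cleavage of the isoxazoline followed by in situ imine hydrolysis unmasks the β-hydroxy ketone under neutral conditions that spare the alkenes and do not epimerise C7 or C8.

**Step 12**
Reactants: 21 8α,12-dihydroxy 11-ketone
Product: 22 6β-acetoxy-9α-angeloyloxyelema-1,3,11(13)-triene-8α,12-diol (5αH,7βH,8βH)
Conditions: Zn, CH2Br2, TiCl4, THF–CH2Cl2, 0 °C → rt
Reagents that add atoms: dibromomethane (BrCBr)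
Why: Takai–Lombardo methylenation is non-basic, so the ketone becomes the 1,1-disubstituted alkene without retro-aldol cleavage, β-elimination of the C6 acetate, acyl migration or attack on the esters.

**Step 13**
Reactants: 22 11(13)-ene-8α,12-diol
Product: 25 6β-acetoxy-9α-angeloyloxyelema-1,3,11(13)-trien-12,8α-olide (5αH,7βH,8βH), via hydroxy enal 23 (not isolated), via lactol 24 (not isolated)
Conditions: MnO2 (activated, excess), CH2Cl2, rt
Reagents that add atoms: none
Why: Oxidative lactonisation: MnO2 oxidises only the allylic primary alcohol, the enal is captured by the cis 8α-hydroxyl as a lactol, and this is oxidised on to the cis-fused α-methylene-γ-butyrolactone with C7 and C8 unchanged.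

**Step 14**
Reactants: 25 α-methylene lactone
Product: 27 6β-acetoxy-9α-angeloyloxy-15-oxoelema-1,3,11(13)-trien-12,8α-olide (CNP0252310.2), via allylic alcohol 26 (not isolated)
Conditions: SeO2, 1,4-dioxane, 70 °C
Reagents that add atoms: selenium dioxide (O=[Se]=O)
Why: Riley oxidation: SeO2 reacts by ene reaction and [2,3]-sigmatropic rearrangement at the methyl group of the only electron-rich alkene that has allylic hydrogens (the vinyl group has none; the lactone methylene and the angelate are electron-poor) and oxidises the allylic alcohol on to the enal.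

**Compound list**
1 | (1R,5R)-(+)-verbenone, (1R,5R)-4,6,6-trimethylbicyclo[3.1.1]hept-3-en-2-one | CC1=CC(=O)[C@@H]2C[C@H]1C2(C)C | starting material
2 | vinylmagnesium bromide | C=C[Mg]Br | starting material
3 | (1R,4S,5S)-4-ethenyl-4,6,6-trimethylbicyclo[3.1.1]heptan-2-one (vinyl anti to the gem-dimethyl bridge) | C=C[C@]1(C)CC(=O)[C@@H]2C[C@H]1C2(C)C | intermediate
4 | (4S,5S)-5-ethenyl-5-methyl-4-(prop-1-en-2-yl)cyclohex-1-en-1-yl acetate | C=C[C@]1(C)CC(OC(C)=O)=CC[C@H]1C(C)=C | intermediate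
5 | (4S,5S)-5-ethenyl-5-methyl-4-(prop-1-en-2-yl)cyclohex-2-en-1-one | C=C[C@]1(C)CC(=O)C=C[C@H]1C(C)=C | intermediate
6 | lithium cross-conjugated dienolate of 5 | C=C[C@]1(C)C=C(O[Li])C=C[C@H]1C(C)=C | intermediate
7 | (3S,4S)-3-ethenyl-3-methyl-4-(prop-1-en-2-yl)cyclohexa-1,5-dien-1-yl trifluoromethanesulfonate | C=C[C@]1(C)C=C(OS(=O)(=O)C(F)(F)F)C=C[C@H]1C(C)=C | intermediate
8 | (5R,6S)-5-ethenyl-5-methyl-6-(prop-1-en-2-yl)cyclohexa-1,3-diene | C=C[C@]1(C)C=CC=C[C@H]1C(C)=C | intermediate
9 | 6α,9α-epidioxy-5β-isopropenyl-10β-methyl-10α-vinylcyclohex-7-ene | C=C[C@]1(C)[C@H]2C=C[C@H](OO2)[C@H]1C(C)=C | intermediate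
10 | 5β-isopropenyl-10β-methyl-10α-vinylcyclohex-7-ene-6α,9α-diol | C=C[C@]1(C)[C@H](O)C=C[C@H](O)[C@H]1C(C)=C | intermediate
11 | 6β-acetoxy-5β-isopropenyl-10β-methyl-10α-vinylcyclohex-7-en-9α-ol | C=C[C@]1(C)[C@H](O)C=C[C@@H](OC(C)=O)[C@H]1C(C)=C | intermediate
12 | ethyl 2-chloro-2-(hydroxyimino)acetate | CCOC(=O)C(Cl)=NO | starting material
13 | bromomagnesium 9α-alkoxide of 11 | C=C[C@]1(C)[C@H](O[Mg]Br)C=C[C@@H](OC(C)=O)[C@H]1C(C)=C | intermediate
14 | ethoxycarbonylformonitrile oxide | CCOC(=O)C#[N+][O-] | intermediate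
15 | ethyl 6β-acetoxy-9α-hydroxy-2-isoxazoline-3-carboxylate, isoxazoline cis-fused on the α face (O on C8, C3 on C7) | C=C[C@]1(C)[C@H](O)[C@@H]2ON=C(C(=O)OCC)[C@@H]2[C@@H](OC(C)=O)[C@H]1C(C)=C | intermediate
16 | angelic acid, (Z)-2-methylbut-2-enoic acid | C/C=C(/C)C(=O)O | starting material
17 | angelic 2,4,6-trichlorobenzoic anhydride | C/C=C(/C)C(=O)OC(=O)c1c(Cl)cc(Cl)cc1Cl | intermediate
18 | 9α-angelate of isoxazoline ester 15 | C=C[C@]1(C)[C@H](OC(=O)/C(C)=C\C)[C@@H]2ON=C(C(=O)OCC)[C@@H]2[C@@H](OC(C)=O)[C@H]1C(C)=C | intermediate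
19 | 6β-acetoxy-9α-angeloyloxy-3-(hydroxymethyl)-2-isoxazoline (α-fused as in 15) | C=C[C@]1(C)[C@H](OC(=O)/C(C)=C\C)[C@@H]2ON=C(CO)[C@@H]2[C@@H](OC(C)=O)[C@H]1C(C)=C | intermediate
20 | 8α-hydroxy 11-imine (β-hydroxy imine) | C=C[C@]1(C)[C@H](OC(=O)/C(C)=C\C)[C@H](O)[C@H](C(=N)CO)[C@@H](OC(C)=O)[C@H]1C(C)=C | intermediate
21 | 6β-acetoxy-9α-angeloyloxy-8α,12-dihydroxy-13-norelema-1,3-dien-11-one | C=C[C@]1(C)[C@H](OC(=O)/C(C)=C\C)[C@H](O)[C@H](C(=O)CO)[C@@H](OC(C)=O)[C@H]1C(C)=C | intermediate
22 | 6β-acetoxy-9α-angeloyloxyelema-1,3,11(13)-triene-8α,12-diol | C=C[C@]1(C)[C@H](OC(=O)/C(C)=C\C)[C@H](O)[C@H](C(=C)CO)[C@@H](OC(C)=O)[C@H]1C(C)=C | intermediate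
23 | 6β-acetoxy-9α-angeloyloxy-8α-hydroxyelema-1,3,11(13)-trien-12-al | C=C[C@]1(C)[C@H](OC(=O)/C(C)=C\C)[C@H](O)[C@H](C(=C)C=O)[C@@H](OC(C)=O)[C@H]1C(C)=C | intermediate
24 | 12-hydroxy-8α,12-epoxide (lactol) of 23 | C=C[C@]1(C)[C@H](OC(=O)/C(C)=C\C)[C@@H]2OC(O)C(=C)[C@@H]2[C@@H](OC(C)=O)[C@H]1C(C)=C | intermediate
25 | 6β-acetoxy-9α-angeloyloxyelema-1,3,11(13)-trien-12,8α-olide | C=C[C@]1(C)[C@H](OC(=O)/C(C)=C\C)[C@@H]2OC(=O)C(=C)[C@@H]2[C@@H](OC(C)=O)[C@H]1C(C)=C | intermediate
26 | 6β-acetoxy-9α-angeloyloxy-15-hydroxyelema-1,3,11(13)-trien-12,8α-olide | C=C[C@]1(C)[C@H](OC(=O)/C(C)=C\C)[C@@H]2OC(=O)C(=C)[C@@H]2[C@@H](OC(C)=O)[C@H]1C(=C)CO | intermediate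
27 | 6β-acetoxy-9α-angeloyloxy-15-oxoelema-1,3,11(13)-trien-12,8α-olide (CNP0252310.2) | C=C[C@]1(C)[C@H](OC(=O)/C(C)=C\C)[C@@H]2OC(=O)C(=C)[C@@H]2[C@@H](OC(C)=O)[C@H]1C(=C)C=O | target

Total steps: 14. Longest linear sequence: 14 steps (1 → 27).

**Steps most likely to fail, with fallbacks**

Step 6 is at risk because the face selectivity of the singlet-oxygen cycloaddition rests only on the C10 methyl and C5 isopropenyl groups, and the diene is prone to hydrogen shifts. The fallback sets out from 5 and comes back at 10, replacing steps 4 to 6. The kinetic lithium enolate of 5 (LDA, THF, −78 °C) is hydroxylated with racemic 2-(phenylsulfonyl)-3-phenyloxaziridine by axial attack anti to the pseudo-axial C10 methyl, giving the 9α-hydroxy enone F1. Weitz–Scheffer epoxidation (H2O2, NaOH, MeOH) trans to the C5 isopropenyl group gives the 6α,7α-epoxy ketone F2. Wharton transposition (N2H4·H2O, AcOH, MeOH) then gives diol 10.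

Step 7 is at risk because Mitsunobu acetate displacement must enter syn to the neighbouring isopropenyl group and can leak into SN2′ attack. The fallback sets out from 10 and comes back at 11. MnO2 oxidises the less hindered allylic 6-hydroxyl to the 9α-hydroxy-6-oxo enone F3. Luche reduction (NaBH4, CeCl3·7H2O, MeOH, −78 °C) delivers hydride anti to the β-axial C10 methyl, giving the 6β,9α-diol F4. Ac2O in pyridine at 0 °C acetylates the less hindered 6-hydroxyl to give 11.

Step 8 is at risk because the ring alkene is an intrinsically slow dipolarophile and the vinyl and isopropenyl groups compete unless the alkoxide acceleration is large. The fallback replaces the cycloaddition by an intramolecular alkylation; it sets out from 11 and comes back at 25, replacing steps 8 to 13.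
- VO(acac)2 and t-BuOOH epoxidise syn to the 9α-hydroxyl, giving the 7α,8α-epoxy alcohol F5.
- MgBr2·OEt2 opens the epoxide at C7 from the β face (chelation to O9, hindered C8), giving the 7β-bromo-8α,9α-diol F6.
- The less hindered 8-hydroxyl is acylated with diethylphosphonoacetic acid (DCC), giving the phosphonoacetate F7.
- Cs2CO3 in MeCN closes the ring by SN2 alkylation at C7 with inversion, giving the cis-fused α-phosphono lactone F8.
- Horner–Wadsworth–Emmons reaction with paraformaldehyde (K2CO3, THF) gives the 9α-hydroxy α-methylene lactone F9.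
- Yamaguchi angeloylation as in step 9 gives 25.

**Further compounds**
F1 | step 6 | 9α-hydroxy-5β-isopropenyl-10β-methyl-10α-vinylcyclohex-6-en-8-one | C=C[C@]1(C)[C@H](O)C(=O)C=C[C@H]1C(C)=C
F2 | step 6 | 6α,7α-epoxy-9α-hydroxy-5β-isopropenyl-10β-methyl-10α-vinylcyclohexan-8-one | C=C[C@]1(C)[C@H](O)C(=O)[C@@H]2O[C@@H]2[C@H]1C(C)=C
F3 | step 7 | 9α-hydroxy-5β-isopropenyl-10β-methyl-10α-vinylcyclohex-7-en-6-one | C=C[C@]1(C)[C@H](O)C=CC(=O)[C@H]1C(C)=C
F4 | step 7 | 5β-isopropenyl-10β-methyl-10α-vinylcyclohex-7-ene-6β,9α-diol | C=C[C@]1(C)[C@H](O)C=C[C@@H](O)[C@H]1C(C)=C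
F5 | step 8 | 6β-acetoxy-7α,8α-epoxy-5β-isopropenyl-10β-methyl-10α-vinylcyclohexan-9α-ol | C=C[C@]1(C)[C@H](O)[C@@H]2O[C@@H]2[C@@H](OC(C)=O)[C@H]1C(C)=C
F6 | step 8 | 6β-acetoxy-7β-bromo-5β-isopropenyl-10β-methyl-10α-vinylcyclohexane-8α,9α-diol | C=C[C@]1(C)[C@H](O)[C@H](O)[C@@H](Br)[C@@H](OC(C)=O)[C@H]1C(C)=C
F7 | step 8 | 8α-O-(diethylphosphonoacetyl) ester of F6 | C=C[C@]1(C)[C@H](O)[C@H](OC(=O)CP(=O)(OCC)OCC)[C@@H](Br)[C@@H](OC(C)=O)[C@H]1C(C)=C
F8 | step 8 | 6β-acetoxy-11-(diethoxyphosphoryl)-9α-hydroxy-13-norelema-1,3-dien-12,8α-olide | C=C[C@]1(C)[C@H](O)[C@@H]2OC(=O)C(P(=O)(OCC)OCC)[C@@H]2[C@@H](OC(C)=O)[C@H]1C(C)=C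
F9 | step 8 | 6β-acetoxy-9α-hydroxyelema-1,3,11(13)-trien-12,8α-olide | C=C[C@]1(C)[C@H](O)[C@@H]2OC(=O)C(=C)[C@@H]2[C@@H](OC(C)=O)[C@H]1C(C)=C
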